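## The problem

Compound 14 is (2R,3R)-taxifolin carrying a prenyl (3-methylbut-2-en-1-yl) ether on O7. Its skeleton is a chroman-4-one: ring C (O1, C2, C3, C4) is fused to the phloroglucinol-type ring A through C4a and C8a, bears the catechol ring B on C2 and a hydroxyl on C3. C2 and C3 are the only stereocentres. They are adjacent and trans, which is the thermodynamically preferred arrangement and can also be inherited from an E alkene, but nothing else in the molecule can dictate their absolute sense, so this must come from a catalyst when ring C is built. Once the C4 ketone exists both centres are fragile: base opens ring C at O1–C2, epimerises the α-ketol and drives it towards the flavonol. The prenyl aryl ether rules out hydrogenolysis, OsO4, peracids, strong protic or Lewis acids and benzylic C–H oxidants, and the free catechol is air-sensitive, so it has to be released last under near-neutral conditions. The feature that allows a short route is that O1–C8a–C4a–C4 is the skeleton of a salicylaldehyde (a 1-oxadiene after activation) and C2–C3 is a styrene oxygenated at its β-carbon. Because C5 also bears a hydroxyl, that aldehyde is a symmetric 2,6-dihydroxybenzaldehyde in which either phenol can become O1. An aldehyde activated at the acetal level delivers C4 already oxygenated, so only an alcohol oxidation separates the cycloadduct from the ketone.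

## Retrosynthesis

**14 to 13.** The last cut is at the two O–Si bonds of ring B, leading back to the bis(silyl ether) 13. Silyl protection is preferred to benzyl, methyl or acetal groups because buffered fluoride is the one deprotection that spares the prenyl alkene, the aryl prenyl ether and the base-sensitive α-ketol. The forward step only has to stay non-basic.

**13 to 12 to 11 to 10.** No skeletal bond is cut here; only oxygen functions are adjusted. The C4 carbonyl of 13 is traced to the benzylic alcohol of diol 12, that to the C4 methyl ether 11, and the C3 hydroxyl of 11 to the acetate 10. Making the ketone from a C4 methylene would need oxidants that attack the prenyl group. Keeping the acetate until the ketone is present would expose a 3-acyloxy-4-ketone to deacylation conditions under which it eliminates or epimerises. In the chosen order C2 and C3 have no adjacent carbonyl until the penultimate step. The forward reactions must cope with a C4–O bond that ionises very easily, which helps the hydrolysis and is a liability elsewhere.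

**10 to 3 and 7.** The strategic cut opens ring C of 10 at O1–C2 and C3–C4. This gives the aldehyde 3 as the four-atom unit and the (E)-enol acetate 7 as the two-atom unit. In the forward sense 3 is taken through its acetal 8 to the methoxy ortho-quinone methide 9, which adds across 7. Cutting O1–C2 alone (oxa-Michael closure) or C4–C4a alone (acylation) would each need a chiral three-carbon chain made beforehand. The double cut instead builds ring C, both stereocentres and the C4 oxygen in one operation from two achiral aromatic pieces, neither of which needs phenol differentiation. The forward reaction must deliver three things: C4 bonded to the acetoxy-bearing carbon, retention of the E geometry as the 2,3-trans relationship, and one enantioface of the alkene.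

**3 to 1 and 2.** The O7–C(prenyl) bond is cut, leading to the trihydroxy aldehyde 1 and bromide 2. Installing the prenyl ether first is preferred to a late alkylation of a finished dihydroflavonol, which would need base on an epimerisable substrate and selectivity among five hydroxyls. The forward step must pick the 4-OH of 1 over the two hydrogen-bonded ortho phenols and O- over C-alkylation.

**7 to 6 to 5 to 4.** The enol C–O bond of 7 is traced to the C–B bond of the (E)-alkenyl boronate 6. The alkene of 6 is traced to the aldehyde 5, and the silyl ethers of 5 to the dihydroxy aldehyde 4. Direct enol acetylation of an arylacetaldehyde gives E/Z mixtures and anti-Markovnikov addition of acetic acid to an arylalkyne favours the Z ester. A stereoretentive copper-mediated C–B to C–O exchange on a boronate of defined geometry is therefore the cleanest source of the E isomer. The forward steps must give the trans boronate and keep its geometry.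

## Roads not taken

**Alternative 1:** The C3–O and C4–O bonds are made last on a finished ring C. The enantioenriched flav-3-ene A1 would be dihydroxylated with catalytic OsO4 and an amine N-oxide on the face opposite the C2 aryl group, giving the 2,3-trans-3,4-cis diol A2.
- Merits: the key reaction is known, and C2 reliably controls C3 and C4 by shielding one face. C4 is oxygenated at the alcohol level, as in the chosen plan.
- Weak points: OsO4 would attack a prenyl alkene before the chromene double bond, so ring A must carry benzyl ethers. After debenzylation, O7 has to be prenylated selectively on a base-sensitive dihydroflavonol. A1 must be obtained enantioenriched by a separate method, and 2-aryl-2H-chromenes can racemise by reversible electrocyclic ring opening.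
- Comparison: this road is stronger where it matters most, since its stereo-determining step is substrate-controlled and precedented. The chosen plan sets against this its convergence, a prenyl ether carried from the first step, and no step that threatens the prenyl alkene.

**Alternative 2:** Ring C is closed at C4–C4a. The acid A3, activated as a mixed anhydride with trifluoroacetic anhydride, would acylate the position ortho to the ether oxygen of its 3,5-bis(benzyloxy)phenyl ring to give the pentabenzyl ketone A4.
- Merits: intramolecular Friedel–Crafts acylation onto a phloroglucinol ether is well established, and the symmetric aryl ring gives one regiochemical outcome. Both stereocentres would be in place before ring closure, so their absolute configuration is only as uncertain as the preparation of A3.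
- Weak points: C2 of A3 is a benzylic aryl ether flanked by an electron-rich ring and may ionise under the acidic activation, with loss of configuration. The five benzyl ethers of A4 can only come off by hydrogenolysis, which the prenyl group does not survive, so prenylation must again be the last, poorly selective step on free taxifolin.
- Comparison: the ring-closing step is safer than the cycloaddition proposed here. The chosen plan sets against this a much shorter sequence and freedom from any late phenol differentiation.

**Alternative 3:** Ring A is assembled last. The ketene-acetal diene A6 would add across the C4a=C8a bond of the bromodihydropyranone A5 (C8 to C8a, C5 to C4a), and loss of HBr and methanol would aromatise the adduct to the tris(silyl) ketone A7.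
- Merits: the 5-hydroxy-7-prenyloxy pattern arises regiodefined, the C4 ketone is present from the start, and only silyl groups remain to be removed.
- Weak points: A5 already holds both stereocentres and would need its own asymmetric synthesis. Its C2 centre sits next to the ring oxygen of a vinylogous ester and can epimerise by ring opening under the amine used for aromatisation. A6 is hydrolytically delicate, and the bromo-substituted enone is a hindered dienophile.
- Comparison: this road is better after the key step, where the chosen plan spends three steps adjusting C3 and C4. The chosen plan sets against this that its stereocentres are created in the ring-forming step itself from two simple achiral arenes.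

Key step: step 5

Remark on the chemistry: the sense of induction of the chiral acid cannot be read from the structures, so the enantiomer that delivers the 2R series is fixed in the first runs and the route is written for it.

Remark on the chemistry: C4 of 10, 11 and 12 is a transient stereocentre, so the SMILES leave it open. C3 is labelled S in 10–12 and R in 13–14 only because the CIP priorities of C2 and C4 swap when C4 becomes a carbonyl; the spatial arrangement is unchanged.

Abbreviations: TBS = tert-butyldimethylsilyl; prenyl = 3-methylbut-2-en-1-yl; Bpin = 4,4,5,5-tetramethyl-1,3,2-dioxaborolan-2-yl.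

## Route

**Step 1**
Reactants: 1 2,4,6-trihydroxybenzaldehyde; 2 prenyl bromide (1-bromo-3-methylbut-2-ene)
Product: 3 2,6-dihydroxy-4-(prenyloxy)benzaldehyde
Conditions: K2CO3 (1.0 equiv), 2 (1.0 equiv, slow addition), DMF, 0 °C → rt
Reagents that add atoms: none
Why: Williamson etherification under weak base: the 4-OH is the most acidic phenol and the only one not held in a hydrogen bond to the formyl group, so one equivalent of K2CO3 should form mainly the 4-phenoxide, and the dipolar aprotic solvent favours O- over C-alkylation.

**Step 2**
Reactants: 4 3,4-dihydroxybenzaldehyde
Product: 5 3,4-bis(tert-butyldimethylsilyloxy)benzaldehyde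
Conditions: TBSCl (2.4 equiv), imidazole (5 equiv), DMF, rt
Reagents that add atoms: tert-butyldimethylsilyl chloride, CC(C)(C)[Si](C)(C)Cl
Why: Standard silylation of phenols with TBSCl and imidazole; the aldehyde is inert, and the bis(silyl) catechol should withstand the carbanion, copper, acid, hydride and MnO2 steps that follow.

**Step 3**
Reactants: 5 3,4-bis(tert-butyldimethylsilyloxy)benzaldehyde
Product: 6 (E)-2-[3,4-bis(tert-butyldimethylsilyloxy)phenyl]ethenylboronic acid pinacol ester
Conditions: CH2(Bpin)2 (1.2 equiv), lithium 2,2,6,6-tetramethylpiperidide (1.2 equiv), THF, 0 °C; then 5, −78 °C → rt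
Reagents that add atoms: bis(4,4,5,5-tetramethyl-1,3,2-dioxaborolan-2-yl)methane, CC1(C)OB(CB2OC(C)(C)C(C)(C)O2)OC1(C)C
Why: Boron-Wittig olefination: the lithiated geminal bis(boronate) adds to the aldehyde and the β-alkoxide expels the O–B unit by syn elimination, which should give the trans-alkenyl boronate; the reagent is deprotonated before 5 is added, so the aryl silyl ethers meet only the hindered carbanion at low temperature.

**Step 4**
Reactants: 6 (E)-2-[3,4-bis(tert-butyldimethylsilyloxy)phenyl]ethenylboronic acid pinacol ester
Product: 7 (E)-2-[3,4-bis(tert-butyldimethylsilyloxy)phenyl]ethenyl acetate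
Conditions: Cu(OAc)2 (2.2 equiv), Et3N (3 equiv), 4 Å molecular sieves, MeCN, rt
Reagents that add atoms: copper diacetate, CC(=O)[O-].CC(=O)[O-].[Cu+2]
Why: Chan–Lam–Evans oxidative C–O coupling of an alkenylboron compound with carboxylate: transmetalation to divalent copper, oxidation to trivalent copper by a second equivalent and C–O reductive elimination all retain the alkene geometry, so the E boronate should give the E enol acetate, acetate being the only O-nucleophile present.

**Step 5**
Reactants: 3 2,6-dihydroxy-4-(prenyloxy)benzaldehyde; 7 (E)-2-[3,4-bis(tert-butyldimethylsilyloxy)phenyl]ethenyl acetate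
Product: 10 (2R,3S)-3-acetoxy-5-hydroxy-4-methoxy-7-(prenyloxy)-3',4'-bis(tert-butyldimethylsilyloxy)flavan (2,3-trans; C4 epimers), via dimethyl acetal 8 (not isolated), via methoxy ortho-quinone methide 9 (not isolated)
Conditions: 3 (1.3 equiv), 7 (1.0 equiv), HC(OMe)3 (1.5 equiv), 3,3'-bis(2,4,6-triisopropylphenyl)-1,1'-binaphthalene-2,2'-diyl hydrogen phosphate (10 mol %, of the appropriate hand for the 2R series), 5 Å molecular sieves, toluene, −20 °C → rt
Reagents that add atoms: trimethyl orthoformate, COC(OC)OC
Why: Proposed new method: acid-catalysed exchange with HC(OMe)3 turns 3 into acetal 8, which loses methanol to the methoxy ortho-quinone methide 9; once protonated this is a benzylic oxocarbenium ion held to the chiral phosphate by its two flanking phenols, and it acts as the 1-oxadiene (O=C8a–C4a=C4) of an inverse-demand hetero-Diels–Alder reaction with 7. The closest known reaction type is the Brønsted-acid-catalysed [4+2] cycloaddition of ortho-quinone methides (including those made from salicylaldehydes and orthoformates, and chiral-phosphoric-acid versions from ortho-hydroxybenzyl alcohols) with styrenes, β-alkylstyrenes and enol ethers to give chromans; a β-acyloxystyrene has not been used as the two-atom partner. Ring C closes in one asynchronous [4+2] event in which the C4–C3 bond forms first and the phenol oxygen then closes the six-membered ring on the benzylic carbon C2 (a 6-exo attack on the cation in the stepwise limit) while the phosphate takes up the phenolic proton. The regiochemistry should follow from charge stabilisation, because attack of C4 on the acetoxy-bearing carbon places the positive charge next to the para-silyloxy ring B, a far better donor than the acyloxy group. The 2,3-trans relationship comes from suprafacial addition to the E alkene, and if the intermediate lives long enough for the acetate to bridge as a 1,3-dioxolan-2-ylium ion, anti opening by the phenol leads to the same trans product. The configuration of C3 is fixed when the C4–C3 bond forms and that of C2 follows from the alkene geometry; both depend on the phosphate shielding one face of the bound heterodiene and on ring B lying endo, so the step needs high heterodiene-face selectivity and high endo selectivity at once, and the C4 epimers of 10 (2,4-cis, 4R, expected to predominate) are separated so that only material of one C2/C3 series is carried on. Chemoselectivity rests on the para-donor styrene being more nucleophilic than the prenyl alkene, which its allylic oxygen deactivates, and on the sieves removing the methanol that could otherwise add to the enol acetate.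

**Step 6**
Reactants: 10 (2R,3S)-3-acetoxy-5-hydroxy-4-methoxy-7-(prenyloxy)-3',4'-bis(tert-butyldimethylsilyloxy)flavan
Product: 11 (2R,3S)-5-hydroxy-4-methoxy-7-(prenyloxy)-3',4'-bis(tert-butyldimethylsilyloxy)flavan-3-ol
Conditions: i-Bu2AlH (3.5 equiv), CH2Cl2, −78 °C; aqueous potassium sodium tartrate
Reagents that add atoms: none
Why: Reductive cleavage of the acetate by i-Bu2AlH (ester to alkoxide and ethanol); the first equivalent is taken by the phenol, the cold non-basic conditions should neither expel methoxide from C4 through the 5-phenoxide nor attack the aryl silyl ethers, and no stereocentre is touched.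

**Step 7**
Reactants: 11 (2R,3S)-5-hydroxy-4-methoxy-7-(prenyloxy)-3',4'-bis(tert-butyldimethylsilyloxy)flavan-3-ol
Product: 12 (2R,3S)-7-(prenyloxy)-3',4'-bis(tert-butyldimethylsilyloxy)flavan-3,4,5-triol (C4 epimers)
Conditions: pyridinium p-toluenesulfonate (0.1 equiv), THF/H2O 4:1, 0.02 M, rt; used crude
Reagents that add atoms: water, O
Why: SN1 hydrolysis of an activated benzylic ether: the C4–OMe bond ionises under very weak acid because the cation is stabilised by O1, the 5-OH and the 7-alkoxy group, and water in large excess at high dilution should capture it before ring A of a second molecule can; C2 and C3 are not involved and the C4 configuration is irrelevant.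

**Step 8**
Reactants: 12 (2R,3S)-7-(prenyloxy)-3',4'-bis(tert-butyldimethylsilyloxy)flavan-3,4,5-triol
Product: 13 (2R,3R)-3,5-dihydroxy-7-(prenyloxy)-3',4'-bis(tert-butyldimethylsilyloxy)flavan-4-one
Conditions: activated MnO2 (15 equiv), CH2Cl2, rt
Reagents that add atoms: none
Why: Activated MnO2 oxidises benzylic alcohols selectively, so the unactivated C3 carbinol and the prenyl ether should be left alone; both C4 epimers converge on the ketone, and the neutral heterogeneous medium should not epimerise the new α-ketol, whose trans form is in any case the stable one.

**Step 9**
Reactants: 13 (2R,3R)-3,5-dihydroxy-7-(prenyloxy)-3',4'-bis(tert-butyldimethylsilyloxy)flavan-4-one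
Product: 14 (2R,3R)-2-(3,4-dihydroxyphenyl)-3,5-dihydroxy-7-(prenyloxy)chroman-4-one (7-O-prenyltaxifolin)
Conditions: Bu4NF (2.5 equiv), AcOH (2.5 equiv), THF, 0 °C
Reagents that add atoms: none
Why: Fluoride-induced cleavage of the two aryl silyl ethers, driven by Si–F bond formation; acetic acid keeps the medium from turning basic, so ring C should stay closed, C2 and C3 should not epimerise, and the catechol is released without air oxidation.

## Compound list

1 | 2,4,6-trihydroxybenzaldehyde | O=Cc1c(O)cc(O)cc1O | starting material
2 | prenyl bromide (1-bromo-3-methylbut-2-ene) | CC(C)=CCBr | starting material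
3 | 2,6-dihydroxy-4-(prenyloxy)benzaldehyde | CC(C)=CCOc1cc(O)c(C=O)c(O)c1 | intermediate
4 | 3,4-dihydroxybenzaldehyde | O=Cc1ccc(O)c(O)c1 | starting material
5 | 3,4-bis(tert-butyldimethylsilyloxy)benzaldehyde | O=Cc1ccc(O[Si](C)(C)C(C)(C)C)c(O[Si](C)(C)C(C)(C)C)c1 | intermediate
6 | (E)-2-[3,4-bis(tert-butyldimethylsilyloxy)phenyl]ethenylboronic acid pinacol ester | CC1(C)OB(/C=C/c2ccc(O[Si](C)(C)C(C)(C)C)c(O[Si](C)(C)C(C)(C)C)c2)OC1(C)C | intermediate
7 | (E)-2-[3,4-bis(tert-butyldimethylsilyloxy)phenyl]ethenyl acetate | CC(=O)O/C=C/c1ccc(O[Si](C)(C)C(C)(C)C)c(O[Si](C)(C)C(C)(C)C)c1 | intermediate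
8 | 2-(dimethoxymethyl)-5-(prenyloxy)benzene-1,3-diol (dimethyl acetal of 3, not isolated) | CC(C)=CCOc1cc(O)c(C(OC)OC)c(O)c1 | intermediate
9 | 5-hydroxy-6-(methoxymethylidene)-3-(prenyloxy)cyclohexa-2,4-dien-1-one (methoxy ortho-quinone methide, either geometry at the exocyclic alkene, not isolated) | CC(C)=CCOC1=CC(=O)C(=COC)C(O)=C1 | intermediate
10 | (2R,3S)-3-acetoxy-5-hydroxy-4-methoxy-7-(prenyloxy)-3',4'-bis(tert-butyldimethylsilyloxy)flavan, 2,3-trans, C4 epimers (4R, 2,4-cis, expected as the main one) | CC(C)=CCOc1cc(O)c2c(c1)O[C@H](c1ccc(O[Si](C)(C)C(C)(C)C)c(O[Si](C)(C)C(C)(C)C)c1)[C@@H](OC(C)=O)C2OC | intermediate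
11 | (2R,3S)-5-hydroxy-4-methoxy-7-(prenyloxy)-3',4'-bis(tert-butyldimethylsilyloxy)flavan-3-ol, 2,3-trans, C4 epimers | CC(C)=CCOc1cc(O)c2c(c1)O[C@H](c1ccc(O[Si](C)(C)C(C)(C)C)c(O[Si](C)(C)C(C)(C)C)c1)[C@@H](O)C2OC | intermediate
12 | (2R,3S)-7-(prenyloxy)-3',4'-bis(tert-butyldimethylsilyloxy)flavan-3,4,5-triol, 2,3-trans, C4 epimers | CC(C)=CCOc1cc(O)c2c(c1)O[C@H](c1ccc(O[Si](C)(C)C(C)(C)C)c(O[Si](C)(C)C(C)(C)C)c1)[C@@H](O)C2O | intermediate
13 | (2R,3R)-3,5-dihydroxy-7-(prenyloxy)-3',4'-bis(tert-butyldimethylsilyloxy)flavan-4-one | CC(C)=CCOc1cc(O)c2c(c1)O[C@H](c1ccc(O[Si](C)(C)C(C)(C)C)c(O[Si](C)(C)C(C)(C)C)c1)[C@@H](O)C2=O | intermediate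
14 | (2R,3R)-2-(3,4-dihydroxyphenyl)-3,5-dihydroxy-7-(prenyloxy)chroman-4-one | CC(C)=CCOc1cc(O)c2c(c1)O[C@H](c1ccc(O)c(O)c1)[C@@H](O)C2=O | target

## Step count and risk

Total: 9 steps. Longest linear sequence: 8 steps (4 → 5 → 6 → 7 → 10 → 11 → 12 → 13 → 14; steps 2–9). The ring A branch contributes one step (step 1) before the junction at step 5.

**Step 5 (key step, proposed new method).**
- The oxocarbenium ion from a 2,4,6-trioxygenated benzaldehyde is strongly stabilised and may react only slowly with a weakly nucleophilic enol ester. That leaves time for acid-induced decomposition of the enol acetate, oligomerisation of the quinone methide, or cycloaddition to the prenyl alkene of another molecule.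
- Attack with the reverse regiochemistry, guided by the acyloxy oxygen, is conceivable.
- Enantiocontrol needs heterodiene-face and endo/exo selectivity together. If either is modest, or if C4 of the product epimerises by re-ionisation, enantiomeric purity is lost as soon as C4 becomes trigonal.
- Fallback by known chemistry, setting out from aldehyde 5 and bromide 2 and rejoining at 13: commercial 2,4,6-trihydroxyacetophenone is 4-O-prenylated with 2 (as in step 1) to 2,6-dihydroxy-4-(prenyloxy)acetophenone F1, and both phenols are capped with chloromethyl methyl ether and i-Pr2NEt to give the bis(methoxymethyl) ether F2. Its lithium enolate (LiN(SiMe3)2, THF, −78 °C → rt) is condensed with 5, with dehydration completed by MsCl/Et3N if needed, to the (E)-chalcone F3. Juliá–Colonna epoxidation (poly-L-leucine, urea–H2O2, DBU, THF) attacks only the enone and should give the (2R,3S)-epoxy ketone F4. Dilute methanolic HCl in THF at 0 °C → rt then removes the two ortho-carbonyl methoxymethyl groups, and the freed phenol opens the epoxide at the benzylic carbon with inversion, which gives the trans ketol 13.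

**Step 7.**
- The C4 cation may be captured by the electron-rich ring A of a second molecule (the proanthocyanidin-type self-condensation) or may lose a proton towards the C3 enol, and the diol 12 is itself acid-labile.
- Fallback from 11, rejoining at 13: DDQ (1.2 equiv) in CH2Cl2/aqueous pH 7 buffer at 0 °C abstracts hydride from the highly activated C4–H. Water adds to the resulting methoxy-substituted cation, and the hemiketal loses methanol to give 13 directly. This bypasses 12 and the diol oxidation of step 8 and makes no new compound (entry F0).

**Step 4.**
- Transmetalation of the pinacol boronate to copper may be slow, so that protodeboronation, oxidative homocoupling or partial loss of geometry competes.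
- Fallback from 6, rejoining at 7: oxidation of the C–B bond with NaBO3·4H2O in THF/H2O gives [3,4-bis(tert-butyldimethylsilyloxy)phenyl]acetaldehyde F5. O-Acetylation of its enolate (Ac2O, KOAc, 120 °C, or Ac2O/Et3N/4-dimethylaminopyridine) gives 7 together with the (Z)-enol acetate F6. The isomers are separated by chromatography, and F6 is recycled by iodine-catalysed equilibration.

**Step 1.**
- Over-alkylation to bis(prenyl) ethers and C-prenylation of the phloroglucinol nucleus may compete with mono-O-alkylation.
- Fallback from 1, rejoining at 3: Mitsunobu etherification with 3-methylbut-2-en-1-ol, PPh3 and diisopropyl azodicarboxylate in THF at 0 °C engages only the most acidic, non-chelated 4-OH under neutral conditions and makes no new compound (entry F0).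

## Further compounds

F1 | step 5 | 2,6-dihydroxy-4-(prenyloxy)acetophenone | CC(=O)c1c(O)cc(OCC=C(C)C)cc1O
F2 | step 5 | 2,6-bis(methoxymethoxy)-4-(prenyloxy)acetophenone | CC(=O)c1c(OCOC)cc(OCC=C(C)C)cc1OCOC
F3 | step 5 | (E)-1-[2,6-bis(methoxymethoxy)-4-(prenyloxy)phenyl]-3-[3,4-bis(tert-butyldimethylsilyloxy)phenyl]prop-2-en-1-one | COCOc1cc(OCC=C(C)C)cc(OCOC)c1C(=O)/C=C/c1ccc(O[Si](C)(C)C(C)(C)C)c(O[Si](C)(C)C(C)(C)C)c1
F4 | step 5 | (2R,3S)-2,3-epoxy-1-[2,6-bis(methoxymethoxy)-4-(prenyloxy)phenyl]-3-[3,4-bis(tert-butyldimethylsilyloxy)phenyl]propan-1-one | COCOc1cc(OCC=C(C)C)cc(OCOC)c1C(=O)[C@@H]1O[C@H]1c1ccc(O[Si](C)(C)C(C)(C)C)c(O[Si](C)(C)C(C)(C)C)c1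
F0 | step 7 | none | none
F5 | step 4 | [3,4-bis(tert-butyldimethylsilyloxy)phenyl]acetaldehyde | O=CCc1ccc(O[Si](C)(C)C(C)(C)C)c(O[Si](C)(C)C(C)(C)C)c1
F6 | step 4 | (Z)-2-[3,4-bis(tert-butyldimethylsilyloxy)phenyl]ethenyl acetate | CC(=O)O/C=C\c1ccc(O[Si](C)(C)C(C)(C)C)c(O[Si](C)(C)C(C)(C)C)c1
F0 | step 1 | none | none
A1 | alternative 1 | (2S)-5,7-bis(benzyloxy)-2-[3,4-bis(tert-butyldimethylsilyloxy)phenyl]-2H-chromene (flav-3-ene; same spatial arrangement at C2 as in 14) | c1ccccc1COc1cc(OCc3ccccc3)c2c(c1)O[C@H](c1ccc(O[Si](C)(C)C(C)(C)C)c(O[Si](C)(C)C(C)(C)C)c1)C=C2
A2 | alternative 1 | (2R,3S,4S)-5,7-bis(benzyloxy)-3',4'-bis(tert-butyldimethylsilyloxy)flavan-3,4-diol (2,3-trans-3,4-cis) | c1ccccc1COc1cc(OCc3ccccc3)c2c(c1)O[C@H](c1ccc(O[Si](C)(C)C(C)(C)C)c(O[Si](C)(C)C(C)(C)C)c1)[C@@H](O)[C@H]2O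
A3 | alternative 2 | (2R,3R)-2-(benzyloxy)-3-[3,4-bis(benzyloxy)phenyl]-3-[3,5-bis(benzyloxy)phenoxy]propanoic acid | c1ccccc1COc1cc(OCc2ccccc2)cc(c1)O[C@H](c1ccc(OCc2ccccc2)c(OCc2ccccc2)c1)[C@@H](OCc1ccccc1)C(=O)O
A4 | alternative 2 | (2R,3R)-3,5,7,3',4'-penta-O-benzyltaxifolin | c1ccccc1COc1cc(OCc3ccccc3)c2c(c1)O[C@H](c1ccc(OCc3ccccc3)c(OCc3ccccc3)c1)[C@@H](OCc1ccccc1)C2=O
A5 | alternative 3 | (2R,3R)-5-bromo-2-[3,4-bis(tert-butyldimethylsilyloxy)phenyl]-3-(tert-butyldimethylsilyloxy)-2,3-dihydro-4H-pyran-4-one | BrC1=CO[C@H](c2ccc(O[Si](C)(C)C(C)(C)C)c(O[Si](C)(C)C(C)(C)C)c2)[C@@H](O[Si](C)(C)C(C)(C)C)C1=O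
A6 | alternative 3 | 1-methoxy-3-(prenyloxy)-1-(trimethylsilyloxy)buta-1,3-diene (either geometry at the ketene acetal) | C=C(OCC=C(C)C)C=C(OC)O[Si](C)(C)C
A7 | alternative 3 | (2R,3R)-3,3',4'-tris-O-(tert-butyldimethylsilyl)-7-O-prenyltaxifolin | CC(C)=CCOc1cc(O)c2c(c1)O[C@H](c1ccc(O[Si](C)(C)C(C)(C)C)c(O[Si](C)(C)C(C)(C)C)c1)[C@@H](O[Si](C)(C)C(C)(C)C)C2=O
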